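**Retrosynthetic overview**

1. The plan rests on the positions of the two C-prenyl groups: C8 of ring A lies para to the oxygen on C5, and C5' of ring B lies ortho to the oxygen on C4'. Each prenyl group can therefore be attached first to that oxygen and then moved to carbon by [3,3] shifts.
2. The C8–CH2 and C5'–CH2 bonds are made last, in one operation on bis-ether 13: a para-Claisen–Cope sequence from the 5-O-prenyl ether and an ortho-Claisen shift from the 4'-O-(1,1-dimethylallyl) ether. The 7- and 3'-MOM groups are then removed.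
3. Bis-ether 13 comes from 3-methoxyflavone 12 by semihydrogenation of a 4'-O-(1,1-dimethylpropargyl) ether. Ring C (the pyranone) is the only ring built, by Algar–Flynn–Oyamada oxidative cyclisation of chalcone 9 followed by O3-methylation.
4. Chalcone 9 is the Claisen–Schmidt union of ketone 4 (ring A: 4-O-MOM, then 6-O-prenyl, from 2,4,6-trihydroxyacetophenone) and aldehyde 8 (ring B, from 3,4-dihydroxybenzaldehyde). On ring B the propargyl ether is placed first, on the more acidic O4, and the MOM group second, on O3.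

Key step: step 9

Remark: the dimethylpropargyl unit is introduced as commercial 3-chloro-3-methylbut-1-yne. The target is achiral; compounds 10 and 14 carry stereocentres only transiently and are racemic. Eu(fod)3 denotes tris(6,6,7,7,8,8,8-heptafluoro-2,2-dimethyloctane-3,5-dionato)europium.

**Route**

Step 1
Reactants: 1 2,4,6-trihydroxyacetophenone
Product: 2 1-[2,6-dihydroxy-4-(methoxymethoxy)phenyl]ethanone
Conditions: MOMCl (1.0 equiv), iPr2NEt (1.1 equiv), THF–CH2Cl2, 0 °C
Reagents that add atoms: chloromethyl methyl ether (MOMCl), COCCl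
Why: Williamson-type alkoxymethylation; the 4-OH is the only hydroxyl not held in a hydrogen bond to the acetyl carbonyl and is the most acidic, so one equivalent of MOMCl should react there.

Step 2
Reactants: 2 1-[2,6-dihydroxy-4-(methoxymethoxy)phenyl]ethanone; 3 prenyl bromide (1-bromo-3-methylbut-2-ene)
Product: 4 1-[2-hydroxy-4-(methoxymethoxy)-6-(3-methylbut-2-enyloxy)phenyl]ethanone
Conditions: K2CO3 (1.1 equiv), acetone, 50 °C
Reagents that add atoms: none
Why: Williamson ether synthesis on one of two equivalent phenols; after the first alkylation the remaining 2-OH is locked in a strong hydrogen bond to the carbonyl and resists a second alkylation, and K2CO3 in acetone favours O- over C-alkylation.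

Step 3
Reactants: 5 3,4-dihydroxybenzaldehyde; 6 3-chloro-3-methylbut-1-yne
Product: 7 3-hydroxy-4-(2-methylbut-3-yn-2-yloxy)benzaldehyde
Conditions: DBU (1.1 equiv), CuCl2·2H2O (1 mol %), MeCN, 0 °C, Ar
Reagents that add atoms: none
Why: Copper-catalysed propargylic substitution (a copper acetylide ionises to an allenylidene-type electrophile that the phenoxide traps at the tertiary carbon); with about one equivalent of base only the 4-OH, para to the formyl group and clearly the more acidic, is deprotonated, so the ether should form on O4.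

Step 4
Reactants: 7 3-hydroxy-4-(2-methylbut-3-yn-2-yloxy)benzaldehyde
Product: 8 3-(methoxymethoxy)-4-(2-methylbut-3-yn-2-yloxy)benzaldehyde
Conditions: MOMCl, iPr2NEt, CH2Cl2, 0 °C to rt
Reagents that add atoms: chloromethyl methyl ether (MOMCl), COCCl
Why: Williamson-type alkoxymethylation of the one remaining phenol; an amine base at low temperature leaves the aldehyde and the tertiary propargyl ether untouched.

Step 5
Reactants: 4 1-[2-hydroxy-4-(methoxymethoxy)-6-(3-methylbut-2-enyloxy)phenyl]ethanone; 8 3-(methoxymethoxy)-4-(2-methylbut-3-yn-2-yloxy)benzaldehyde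
Product: 9 (E)-1-[2-hydroxy-4-(methoxymethoxy)-6-(3-methylbut-2-enyloxy)phenyl]-3-[3-(methoxymethoxy)-4-(2-methylbut-3-yn-2-yloxy)phenyl]prop-2-en-1-one
Conditions: KOH, EtOH–H2O, rt; quench with aq. NH4Cl
Reagents that add atoms: none
Why: Claisen–Schmidt condensation; the aldehyde cannot enolise, the methyl ketone is the only enolisable partner, and reversible addition followed by E1cB loss of water gives the conjugated (E)-enone, while the MOM, prenyl and propargyl ethers are stable to alkali.

Step 6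
Reactants: 9 chalcone
Product: 11 3-hydroxy-7-(methoxymethoxy)-2-[3-(methoxymethoxy)-4-(2-methylbut-3-yn-2-yloxy)phenyl]-5-(3-methylbut-2-enyloxy)-4H-chromen-4-one, via trans-dihydroflavonol 10 (not isolated)
Conditions: 30% aq. H2O2, 2 M aq. NaOH, MeOH–THF, 0 °C to rt
Reagents that add atoms: hydrogen peroxide, OO
Why: Algar–Flynn–Oyamada oxidative cyclisation; hydroperoxide oxidises the enone, the 2'-phenoxide closes ring C at the benzylic carbon in the 6-endo sense to give the racemic trans (diequatorial) dihydroflavonol 10, whose two stereocentres are erased on further oxidation to the flavonol, and the para-alkoxy group of ring B should favour this benzylic closure over the 5-exo path to an aurone, while the isolated alkene and the alkyne are inert to alkaline peroxide.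

Step 7
Reactants: 11 3-hydroxyflavone
Product: 12 3-methoxy-7-(methoxymethoxy)-2-[3-(methoxymethoxy)-4-(2-methylbut-3-yn-2-yloxy)phenyl]-5-(3-methylbut-2-enyloxy)-4H-chromen-4-one
Conditions: MeI, K2CO3, acetone, 45 °C
Reagents that add atoms: iodomethane, CI
Why: Williamson O-methylation of the only free hydroxyl, the 3-OH, which is acidic enough for K2CO3, whereas the terminal alkyne C–H is not deprotonated.

Step 8
Reactants: 12 3-methoxyflavone propargyl ether
Product: 13 3-methoxy-7-(methoxymethoxy)-2-[3-(methoxymethoxy)-4-(2-methylbut-3-en-2-yloxy)phenyl]-5-(3-methylbut-2-enyloxy)-4H-chromen-4-one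
Conditions: H2 (1 atm), Pd/CaCO3 poisoned with Pb(OAc)2 (Lindlar catalyst), quinoline, EtOAc, rt, stopped after one equivalent of H2
Reagents that add atoms: none
Why: Lindlar semihydrogenation; the lead-poisoned palladium surface reduces the terminal alkyne to the vinyl group and is too weak to attack the trisubstituted prenyl alkene, the chromone double bond or the allylic C–O bonds.

Step 9
Reactants: 13 5-O-prenyl 4'-O-(1,1-dimethylallyl) bis-ether
Product: 16 5-hydroxy-2-[4-hydroxy-3-(methoxymethoxy)-5-(3-methylbut-2-enyl)phenyl]-3-methoxy-7-(methoxymethoxy)-8-(3-methylbut-2-enyl)-4H-chromen-4-one, via ring A C6 dienone 14 (not isolated), via 8-prenyl 5-hydroxy flavone 15 (not isolated)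
Conditions: Eu(fod)3 (15 mol %), NaHCO3, PhCl, 80 °C then 110 °C, Ar
Reagents that add atoms: none
Why: Eu(fod)3 chelates the C4 carbonyl and the C5 ether oxygen, which weakens the O–CH2 bond so that the prenyl group moves by a [3,3] shift with allylic inversion to C6 (dienone 14); the crowded 1,1-dimethylallyl group then travels on by a Cope [3,3] shift across C7=C8 to C8, which restores a linear prenyl group, and enolisation gives the hydrogen-bonded 5-phenol 15. On ring B the tertiary 1,1-dimethylallyl ether undergoes a single aromatic ortho-Claisen shift to C5', again with allylic inversion, so the linear prenyl group and the free 4'-OH appear directly after tautomerisation; the europium centre, which can bind O4' and the neighbouring MOM oxygen, should assist this shift as well. The closest known reactions are the europium-catalysed para-Claisen–Cope rearrangement of 5-O-prenyl flavonoids and the ortho-Claisen rearrangement of aryl 1,1-dimethylallyl ethers. No ring is closed and no stereocentre remains in the product (C6 of 14 is stereogenic only in passing). The step needs C8 rather than C6 on ring A and C5' rather than C3' on ring B: the first should follow because, under the mild catalysed conditions, the Cope shift away from the quaternary centre wedged between C5=O and the C7 OMOM group is expected to be faster than enolisation at C6, and the second because C3' already carries oxygen, so a shift to that carbon gives a dienone that cannot enolise and can only revert. NaHCO3 buffers traces of acid so that neither allyl ether is lost by ionisation.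

Step 10
Reactants: 16 7,3'-bis-MOM ether of the target
Product: 17 5,7-dihydroxy-2-[3,4-dihydroxy-5-(3-methylbut-2-enyl)phenyl]-3-methoxy-8-(3-methylbut-2-enyl)-4H-chromen-4-one (5,7,3',4'-tetrahydroxy-3-methoxy-8,5'-diprenylflavone)
Conditions: 3 M aq. HCl, MeOH, 45 °C, Ar, short reaction time
Reagents that add atoms: none
Why: Acid-catalysed acetal methanolysis of the two aryl MOM ethers; dilute acid, moderate temperature and short contact are chosen so that the o-prenylphenol units are not protonated to tertiary cations, which would close chroman rings.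

**Compound list**

1 | 2,4,6-trihydroxyacetophenone | CC(=O)c1c(O)cc(O)cc1O | starting material
2 | 1-[2,6-dihydroxy-4-(methoxymethoxy)phenyl]ethanone | CC(=O)c1c(O)cc(OCOC)cc1O | intermediate
3 | prenyl bromide (1-bromo-3-methylbut-2-ene) | CC(C)=CCBr | starting material
4 | 1-[2-hydroxy-4-(methoxymethoxy)-6-(3-methylbut-2-enyloxy)phenyl]ethanone | CC(=O)c1c(O)cc(OCOC)cc1OCC=C(C)C | intermediate
5 | 3,4-dihydroxybenzaldehyde | O=Cc1ccc(O)c(O)c1 | starting material
6 | 3-chloro-3-methylbut-1-yne | CC(C)(Cl)C#C | starting material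
7 | 3-hydroxy-4-(2-methylbut-3-yn-2-yloxy)benzaldehyde | O=Cc1ccc(OC(C)(C)C#C)c(O)c1 | intermediate
8 | 3-(methoxymethoxy)-4-(2-methylbut-3-yn-2-yloxy)benzaldehyde | O=Cc1ccc(OC(C)(C)C#C)c(OCOC)c1 | intermediate
9 | (E)-1-[2-hydroxy-4-(methoxymethoxy)-6-(3-methylbut-2-enyloxy)phenyl]-3-[3-(methoxymethoxy)-4-(2-methylbut-3-yn-2-yloxy)phenyl]prop-2-en-1-one | COCOc1cc(O)c(C(=O)/C=C/c2ccc(OC(C)(C)C#C)c(OCOC)c2)c(OCC=C(C)C)c1 | intermediate
10 | rac-(2R,3R)-3-hydroxy-7-(methoxymethoxy)-2-[3-(methoxymethoxy)-4-(2-methylbut-3-yn-2-yloxy)phenyl]-5-(3-methylbut-2-enyloxy)chroman-4-one (trans-dihydroflavonol, one enantiomer drawn, not isolated, step 6) | C#CC(C)(C)Oc1ccc(cc1OCOC)[C@@H]1[C@H](C(=O)c2c(OCC=C(C)C)cc(OCOC)cc2O1)O | intermediate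
11 | 3-hydroxy-7-(methoxymethoxy)-2-[3-(methoxymethoxy)-4-(2-methylbut-3-yn-2-yloxy)phenyl]-5-(3-methylbut-2-enyloxy)-4H-chromen-4-one | Oc1c(-c2ccc(OC(C)(C)C#C)c(OCOC)c2)oc2cc(OCOC)cc(OCC=C(C)C)c2c1=O | intermediate
12 | 3-methoxy-7-(methoxymethoxy)-2-[3-(methoxymethoxy)-4-(2-methylbut-3-yn-2-yloxy)phenyl]-5-(3-methylbut-2-enyloxy)-4H-chromen-4-one | COc1c(-c2ccc(OC(C)(C)C#C)c(OCOC)c2)oc2cc(OCOC)cc(OCC=C(C)C)c2c1=O | intermediate
13 | 3-methoxy-7-(methoxymethoxy)-2-[3-(methoxymethoxy)-4-(2-methylbut-3-en-2-yloxy)phenyl]-5-(3-methylbut-2-enyloxy)-4H-chromen-4-one | COc1c(-c2ccc(OC(C)(C)C=C)c(OCOC)c2)oc2cc(OCOC)cc(OCC=C(C)C)c2c1=O | intermediate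
14 | 3-methoxy-7-(methoxymethoxy)-2-[3-(methoxymethoxy)-4-(2-methylbut-3-en-2-yloxy)phenyl]-6-(2-methylbut-3-en-2-yl)-6H-chromene-4,5-dione (racemic at C6, not isolated, step 9) | COC1=C(c2ccc(OC(C)(C)C=C)c(OCOC)c2)OC2=C(C1=O)C(=O)C(C(C)(C)C=C)C(OCOC)=C2 | intermediate
15 | 5-hydroxy-3-methoxy-7-(methoxymethoxy)-2-[3-(methoxymethoxy)-4-(2-methylbut-3-en-2-yloxy)phenyl]-8-(3-methylbut-2-enyl)-4H-chromen-4-one (not isolated, step 9) | COc1c(-c2ccc(OC(C)(C)C=C)c(OCOC)c2)oc2c(CC=C(C)C)c(OCOC)cc(O)c2c1=O | intermediate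
16 | 5-hydroxy-2-[4-hydroxy-3-(methoxymethoxy)-5-(3-methylbut-2-enyl)phenyl]-3-methoxy-7-(methoxymethoxy)-8-(3-methylbut-2-enyl)-4H-chromen-4-one | COc1c(-c2cc(OCOC)c(O)c(CC=C(C)C)c2)oc2c(CC=C(C)C)c(OCOC)cc(O)c2c1=O | intermediate
17 | 5,7,3',4'-tetrahydroxy-3-methoxy-8,5'-diprenylflavone | COc1c(-c2cc(O)c(O)c(CC=C(C)C)c2)oc2c(CC=C(C)C)c(O)cc(O)c2c1=O | target

**Step count**

Total: 10 steps. Longest linear sequence: 8 steps (1, 2, 5, 6, 7, 8, 9, 10; the branch 3, 4 is equally long up to the junction at step 5).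

**Steps most likely to fail**

Step 9 (key step). Three processes can spoil it:
- the C6 dienone may enolise before the Cope shift, leaving a 1,1-dimethylallyl group on C6;
- the tertiary allyl group on O4' may be lost by Lewis-acid ionisation before it migrates;
- the freed o-prenylphenols may cyclise on prolonged heating.

The fallback separates the two rearrangements and brings the C5' prenyl group in with the aldehyde. It sets out from aldehyde 8 (with ketone 4) and returns to the route at target 17.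
- Aldehyde 8 would be semihydrogenated (H2, Pd/CaCO3 poisoned with Pb(OAc)2, quinoline, EtOAc) to 3-(methoxymethoxy)-4-(2-methylbut-3-en-2-yloxy)benzaldehyde F1.
- Heating F1 in toluene at 110 °C without any Lewis acid should give, by ortho-Claisen rearrangement, 4-hydroxy-3-(methoxymethoxy)-5-(3-methylbut-2-enyl)benzaldehyde F2.
- MOMCl/iPr2NEt caps the new phenol as 3,4-bis(methoxymethoxy)-5-(3-methylbut-2-enyl)benzaldehyde F3.
- Claisen–Schmidt condensation of F3 with ketone 4 (KOH, EtOH) gives the 3,4-bis-MOM 5-prenyl chalcone F4.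
- Algar–Flynn–Oyamada oxidation (H2O2, NaOH, MeOH) passes through the trans-dihydroflavonol F5 to the 3-hydroxyflavone F6, and MeI/K2CO3 gives the 3-methoxy 5-O-prenyl flavone F7.
- Eu(fod)3/NaHCO3 in PhCl at 80 °C now has to move only the ring A prenyl group, through the C6 dienone F8, to the 5-hydroxy-8-prenyl tris-MOM flavone F9.
- Aqueous HCl in MeOH removes the three MOM groups and delivers 17.

Step 6. The 6'-alkoxy group can steer ring closure to the α-carbon (5-exo), which diverts material to an aurone instead of the flavonol.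

The fallback builds ring C by acyl transfer, so the regiochemistry of ring closure is fixed and O3 is already methylated. It sets out from aldehyde 8 and from commercial 2-methoxy-1-(2,4,6-trihydroxyphenyl)ethanone (COCC(=O)c1c(O)cc(O)cc1O), and returns at 3-methoxyflavone 12.
- Pinnick oxidation of 8 (NaClO2, NaH2PO4, 2-methylbut-2-ene, tBuOH–H2O) gives 3-(methoxymethoxy)-4-(2-methylbut-3-yn-2-yloxy)benzoic acid F10.
- The methoxy ketone is treated as in steps 1 and 2: MOMCl/iPr2NEt gives 1-[2,6-dihydroxy-4-(methoxymethoxy)phenyl]-2-methoxyethanone F11, and prenyl bromide 3/K2CO3 gives 1-[2-hydroxy-4-(methoxymethoxy)-6-(3-methylbut-2-enyloxy)phenyl]-2-methoxyethanone F12.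
- Esterification of F12 with F10 (N-(3-dimethylaminopropyl)-N'-ethylcarbodiimide hydrochloride, DMAP, CH2Cl2) gives the aryl benzoate F13.
- Baker–Venkataraman rearrangement (KOtBu, THF, 0 °C) gives the 2-methoxy-1,3-diketone F14.
- Buffered cyclodehydration (NaOAc, AcOH, 60 °C) closes ring C to 12.

Step 3. The ether may form on O3 or on both oxygens, and the copper salt may oxidise or sequester the free catechol.

The fallback fixes the regiochemistry with a temporary benzyl group, so that the tertiary propargylation is run on a monophenol. It sets out from 3,4-dihydroxybenzaldehyde 5 and returns at aldehyde 8.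
- Weak-base benzylation (BnBr, NaHCO3, NaI, DMF, 40 °C), which alkylates only the more acidic O4, gives 4-(benzyloxy)-3-hydroxybenzaldehyde F15.
- MOMCl/iPr2NEt gives 4-(benzyloxy)-3-(methoxymethoxy)benzaldehyde F16.
- Hydrogenolysis (H2, Pd/C, EtOAc, stopped at one equivalent) gives 4-hydroxy-3-(methoxymethoxy)benzaldehyde F17.
- F17 is etherified with chloride 6 under the conditions of step 3 (DBU, CuCl2·2H2O, MeCN, 0 °C) to give 8.

**Further compounds**

F1 | step 9 | 3-(methoxymethoxy)-4-(2-methylbut-3-en-2-yloxy)benzaldehyde | O=Cc1ccc(OC(C)(C)C=C)c(OCOC)c1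
F2 | step 9 | 4-hydroxy-3-(methoxymethoxy)-5-(3-methylbut-2-enyl)benzaldehyde | O=Cc1cc(OCOC)c(O)c(CC=C(C)C)c1
F3 | step 9 | 3,4-bis(methoxymethoxy)-5-(3-methylbut-2-enyl)benzaldehyde | O=Cc1cc(OCOC)c(OCOC)c(CC=C(C)C)c1
F4 | step 9 | (E)-3-[3,4-bis(methoxymethoxy)-5-(3-methylbut-2-enyl)phenyl]-1-[2-hydroxy-4-(methoxymethoxy)-6-(3-methylbut-2-enyloxy)phenyl]prop-2-en-1-one | COCOc1cc(O)c(C(=O)/C=C/c2cc(OCOC)c(OCOC)c(CC=C(C)C)c2)c(OCC=C(C)C)c1
F5 | step 9 | rac-(2R,3R)-2-[3,4-bis(methoxymethoxy)-5-(3-methylbut-2-enyl)phenyl]-3-hydroxy-7-(methoxymethoxy)-5-(3-methylbut-2-enyloxy)chroman-4-one (trans, one enantiomer drawn, not isolated) | COCOc1c(OCOC)cc(cc1CC=C(C)C)[C@@H]1[C@H](C(=O)c2c(OCC=C(C)C)cc(OCOC)cc2O1)O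
F6 | step 9 | 2-[3,4-bis(methoxymethoxy)-5-(3-methylbut-2-enyl)phenyl]-3-hydroxy-7-(methoxymethoxy)-5-(3-methylbut-2-enyloxy)-4H-chromen-4-one | Oc1c(-c2cc(OCOC)c(OCOC)c(CC=C(C)C)c2)oc2cc(OCOC)cc(OCC=C(C)C)c2c1=O
F7 | step 9 | 2-[3,4-bis(methoxymethoxy)-5-(3-methylbut-2-enyl)phenyl]-3-methoxy-7-(methoxymethoxy)-5-(3-methylbut-2-enyloxy)-4H-chromen-4-one | COc1c(-c2cc(OCOC)c(OCOC)c(CC=C(C)C)c2)oc2cc(OCOC)cc(OCC=C(C)C)c2c1=O
F8 | step 9 | 2-[3,4-bis(methoxymethoxy)-5-(3-methylbut-2-enyl)phenyl]-3-methoxy-7-(methoxymethoxy)-6-(2-methylbut-3-en-2-yl)-6H-chromene-4,5-dione (racemic at C6, not isolated) | COC1=C(c2cc(OCOC)c(OCOC)c(CC=C(C)C)c2)OC2=C(C1=O)C(=O)C(C(C)(C)C=C)C(OCOC)=C2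
F9 | step 9 | 2-[3,4-bis(methoxymethoxy)-5-(3-methylbut-2-enyl)phenyl]-5-hydroxy-3-methoxy-7-(methoxymethoxy)-8-(3-methylbut-2-enyl)-4H-chromen-4-one | COc1c(-c2cc(OCOC)c(OCOC)c(CC=C(C)C)c2)oc2c(CC=C(C)C)c(OCOC)cc(O)c2c1=O
F10 | step 6 | 3-(methoxymethoxy)-4-(2-methylbut-3-yn-2-yloxy)benzoic acid | OC(=O)c1ccc(OC(C)(C)C#C)c(OCOC)c1
F11 | step 6 | 1-[2,6-dihydroxy-4-(methoxymethoxy)phenyl]-2-methoxyethanone | COCC(=O)c1c(O)cc(OCOC)cc1O
F12 | step 6 | 1-[2-hydroxy-4-(methoxymethoxy)-6-(3-methylbut-2-enyloxy)phenyl]-2-methoxyethanone | COCC(=O)c1c(O)cc(OCOC)cc1OCC=C(C)C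
F13 | step 6 | 2-(2-methoxyacetyl)-5-(methoxymethoxy)-3-(3-methylbut-2-enyloxy)phenyl 3-(methoxymethoxy)-4-(2-methylbut-3-yn-2-yloxy)benzoate | COCC(=O)c1c(OC(=O)c2ccc(OC(C)(C)C#C)c(OCOC)c2)cc(OCOC)cc1OCC=C(C)C
F14 | step 6 | 1-[2-hydroxy-4-(methoxymethoxy)-6-(3-methylbut-2-enyloxy)phenyl]-2-methoxy-3-[3-(methoxymethoxy)-4-(2-methylbut-3-yn-2-yloxy)phenyl]propane-1,3-dione | COC(C(=O)c1ccc(OC(C)(C)C#C)c(OCOC)c1)C(=O)c1c(O)cc(OCOC)cc1OCC=C(C)C
F15 | step 3 | 4-(benzyloxy)-3-hydroxybenzaldehyde | O=Cc1ccc(OCc2ccccc2)c(O)c1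
F16 | step 3 | 4-(benzyloxy)-3-(methoxymethoxy)benzaldehyde | O=Cc1ccc(OCc2ccccc2)c(OCOC)c1
F17 | step 3 | 4-hydroxy-3-(methoxymethoxy)benzaldehyde | O=Cc1ccc(O)c(OCOC)c1
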